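The numbers of this flask were chosen freely; no experiment stands behind them.

Which flask ends with the longer chains, and by how many monomer units per chain?

in all of them: initiator 0.34 µM; time 1.5 min
- spring: free monomer 0.20 mM
- summer: free monomer 0.10 mM

    free monomer + initiating radical → growing radical + monomer in chains (k1 = 3.85 × 10⁷ M⁻¹ s⁻¹)
    free monomer + growing radical → monomer in chains + growing radical, rate k2*[growing radical]*[free monomer] (k2 = 1.41 × 10⁶ M⁻¹ s⁻¹)
    2 growing radical → dead chain (k3 = 4 × 10⁶ M⁻¹ s⁻¹)
    initiator → 2 initiating radical (k4 = 0.00981 s⁻¹)

- where a step has two of a species, its rate is k times that concentration squared, and two are used at each turn
- the average divides the monomer in chains by the number of chains, living and dead together; two radicals that join make one chain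
- run time (spring): 1.5 min

- which of the two ends with the longer chains by the average number of monomer units in a chain (living and dead chains, two that joined counted as one) ("neither" if they lie within 10 %) (spring / summer / neither)
- average number of monomer units in a chain (living and dead chains, two that joined counted as one) at the end, spring
- average number of monomer units in a chain (living and dead chains, two that joined counted as one) at the end, summer

Bench note, reckoned by hand. Spring and summer start with free monomer and initiator, and initiator breaks with a half-life of 1.2 min. At the summer charge, an initiating radical meets free monomer within 2.60 × 10⁻⁴ s, so count each one as a chain begun. First round: suppose the radicals have joined in pairs, and the chains equal the initiator decomposed, 1.99 × 10⁻⁴ mM. Go round again: growing radicals, at concentration L, still stand unjoined, and each counts as a whole chain. Take L at quasi-steady state, where making balances joining; that reckons L at the end as 1.86 × 10⁻⁵ mM. Carry the chain count C, decomposed initiator plus half of L: 2.09 × 10⁻⁴ mM. Expect the same C in both flasks.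

Growth over the falling L leaves 5.17 % of the free monomer in each flask. Dividing the rest by C gives 909 units in spring and 454 in summer. Don't top up initiator: it raises C.

The forecast gives spring, with 903 (870 to 935) and 452 (435 to 468): “The chain count and fractional conversion do not depend on the starting monomer, so doubling it in spring doubles the average length.” My spring figure stands slightly higher.

Spring ends longer, at 904 units against 452 in summer. At the end of summer, free monomer has a half-life of 0.43 min by chain growth, shorter than the 1.2 min of initiator. At 0.750 min summer growth has 83 % of its turnover up to the end behind it, while 64.3 % of the initiator charged still stands. Summer's monomer in chains, 94.5 % of the free monomer charged, over C reads 453. Cut summer's initiator to 2.0 × 10⁻⁴ mM: C becomes 1.24 × 10⁻⁴ mM, and 88.8 % in chains over it reads 714, where that flask gives 713.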